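**Plan**

- Numbering used throughout: the benzene ring of the target carries the acetoxy group on C1, free hydroxyls on C2 and C4, and the pentadecyl chain on C6.
- Retrosynthetic cuts, in order: the O2 and O4 hydrogens are masked as benzyl ethers; the O1–acetyl bond; the C1–O bond (traced back to C1–B); the C1–B bond together with the C6–chain bond; last, the C2–O and C4–O bonds, back to 1,3,5-trifluorobenzene.
- Enabling feature: C6 (chain) and C1 (acetoxy) are adjacent carbons of the single benzene ring, and the other neighbour of C1 is the oxygenated C2. An aryne spanning C1–C6 with that oxygen beside it should take a carbon nucleophile at C6 and leave the metal on C1.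
- Forward order: no ring is formed, the benzene ring is bought. O2 and O4 are installed by double SNAr, the chain (C6) and boron (C1) are joined in one aryne step, boron is exchanged for oxygen, O1 is acetylated, and the benzyl ethers are removed.
- Stereochemistry: none to set; the target has no stereocentre and no stereogenic double bond.

Key step: step 3

Remark on the chemistry: benzyl ethers are chosen for O2 and O4 because hydrogenolysis frees them without acid, base or alcohol, any of which could move or cleave the O1 acetate.

**Route**

Step 1
Reactants: 1 1,3,5-trifluorobenzene; 2 benzyl alcohol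
Product: 5 1,3-bis(benzyloxy)-5-fluorobenzene, via sodium benzyloxide 3 (not isolated), via monobenzyl ether 4 (not isolated)
Conditions: BnOH (2.2 equiv), NaH (2.1 equiv), NMP, 0 °C → rt; then 1 (1.0 equiv), rt → 100 °C (closed vessel)
Reagents that add atoms: benzyl alcohol (second equivalent of 2), OCc1ccccc1
Why: Two successive nucleophilic aromatic substitutions (SNAr) by alkoxide 3, in which each C–F carbon of 1 is activated by the inductive pull of the meta fluorines, monoether 4 remains reactive enough for one more substitution on heating, and every benzyloxy group introduced lowers the activation further, so about two equivalents of alkoxide in a dipolar aprotic solvent should stop at the monofluoro bis-ether 5.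

Step 2
Reactants: 6 1-bromopentadecane
Product: 7 pentadecylmagnesium bromide
Conditions: Mg turnings (1.2 equiv), I2 (cat.), THF, gentle reflux; kept as a titrated solution
Reagents that add atoms: magnesium, [Mg]
Why: Grignard formation by insertion of magnesium into a primary C–Br bond is routine for long-chain alkyl bromides, and slow addition of the bromide should keep Wurtz coupling low.

Step 3
Reactants: 5 1,3-bis(benzyloxy)-5-fluorobenzene; 7 pentadecylmagnesium bromide; 8 trimethyl borate
Product: 13 [2,4-bis(benzyloxy)-6-pentadecylphenyl]boronic acid, via aryllithium 9 (not isolated), via aryne 10 (not isolated), via arylmagnesium bromide 11 (not isolated), via dimethyl boronate 12 (not isolated)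
Conditions: 2,2,6,6-tetramethylpiperidine (1.15 equiv), n-BuLi (1.1 equiv), THF, 0 °C, to form lithium 2,2,6,6-tetramethylpiperidide (LiTMP); 5, −78 °C, 1 h; 7 (3 equiv), −78 °C → rt; B(OMe)3 (6 equiv), −78 °C → rt; cold 1 M HCl
Reagents that add atoms: water (hydrolytic work-up), O
Why: LiTMP removes the ring proton of 5 that sits between fluorine and a benzyloxy group, the most acidic C–H of the molecule, and aryllithium 9 loses LiF on warming to give 3,5-bis(benzyloxy)benzyne 10 in the presence of an excess of Grignard reagent 7. The alkylmagnesium adds across the strained triple bond (aryne carbomagnesiation), its carbon bonding to the aryne carbon remote from the flanking benzyloxy group (future C6) and magnesium ending on the neighbouring carbon (future C1), after which arylmagnesium 11 is captured by B(OMe)3 and boronate 12 is hydrolysed to 13 by the acidic work-up. The closest known reaction type is the addition of Grignard and organolithium reagents to 3-alkoxyarynes with electrophilic quench of the resulting aryl–metal bond, combined with the standard borylation of arylmagnesium halides by trialkyl borates. No ring closes and no stereocentre is formed, so only regioselectivity and chemoselectivity matter. The regioselectivity is secured by the benzyloxy group on C2 beside the triple bond, whose inductive pull stabilises the carbanion developing at C1 and distorts the aryne so that C6 is the more electrophilic terminus, while the C4 benzyloxy group is too remote to oppose it. Chemoselectivity rests on the much higher kinetic acidity of the ring position flanked by F and O compared with the benzylic CH2 groups at −78 °C, on the bulk of the amide, which adds to arynes slowly, and on the excess of Grignard reagent, which should outrun capture of the aryne by 9.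

Step 4
Reactants: 13 [2,4-bis(benzyloxy)-6-pentadecylphenyl]boronic acid
Product: 15 2,4-bis(benzyloxy)-6-pentadecylphenol, via aryl borate 14 (not isolated)
Conditions: 30% aq H2O2, THF/EtOH, 0 °C → rt; then aq Na2S2O3
Reagents that add atoms: hydrogen peroxide, OO
Why: Oxidation of an arylboronic acid with hydrogen peroxide proceeds by addition of hydroperoxide to boron, 1,2-shift of the aryl group from boron to oxygen and hydrolysis of borate ester 14 to the phenol, a sequence that leaves benzyl ethers untouched.

Step 5
Reactants: 15 2,4-bis(benzyloxy)-6-pentadecylphenol
Product: 16 2,4-bis(benzyloxy)-6-pentadecylphenyl acetate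
Conditions: Ac2O (1.5 equiv), pyridine, DMAP (cat.), CH2Cl2, 0 °C → rt
Reagents that add atoms: acetic anhydride, CC(=O)OC(C)=O
Why: O-Acylation of the phenol under nucleophilic catalysis by DMAP should overcome the flanking benzyloxy and pentadecyl groups, and 15 offers no other site that can be acylated.

Step 6
Reactants: 16 2,4-bis(benzyloxy)-6-pentadecylphenyl acetate
Product: 17 2,4-dihydroxy-6-pentadecylphenyl acetate
Conditions: H2 (1 atm), 10% Pd/C, EtOAc, rt; filtration through Celite, no base, no alcohol
Reagents that add atoms: none
Why: Heterogeneous hydrogenolysis of the two benzylic C–O bonds over Pd/C in a neutral aprotic solvent should free the C2 and C4 hydroxyls while the aryl acetate, which is not benzylic and meets neither base nor alcohol, stays on O1.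

**Compound list**

1 | 1,3,5-trifluorobenzene | Fc1cc(F)cc(F)c1 | starting material
2 | benzyl alcohol | OCc1ccccc1 | starting material
3 | sodium benzyloxide | [Na+].[O-]Cc1ccccc1 | intermediate
4 | 1-(benzyloxy)-3,5-difluorobenzene | Fc1cc(F)cc(OCc2ccccc2)c1 | intermediate
5 | 1,3-bis(benzyloxy)-5-fluorobenzene | Fc1cc(OCc2ccccc2)cc(OCc2ccccc2)c1 | intermediate
6 | 1-bromopentadecane | CCCCCCCCCCCCCCCBr | starting material
7 | pentadecylmagnesium bromide | CCCCCCCCCCCCCCC[Mg]Br | intermediate
8 | trimethyl borate | COB(OC)OC | starting material
9 | [2,4-bis(benzyloxy)-6-fluorophenyl]lithium | [Li]c1c(F)cc(OCc2ccccc2)cc1OCc1ccccc1 | intermediate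
10 | 3,5-bis(benzyloxy)benzyne (1,2-didehydro-3,5-bis(benzyloxy)benzene) | C1#CC(OCc2ccccc2)=CC(OCc2ccccc2)=C1 | intermediate
11 | [2,4-bis(benzyloxy)-6-pentadecylphenyl]magnesium bromide | CCCCCCCCCCCCCCCc1cc(OCc2ccccc2)cc(OCc2ccccc2)c1[Mg]Br | intermediate
12 | dimethyl [2,4-bis(benzyloxy)-6-pentadecylphenyl]boronate | CCCCCCCCCCCCCCCc1cc(OCc2ccccc2)cc(OCc2ccccc2)c1B(OC)OC | intermediate
13 | [2,4-bis(benzyloxy)-6-pentadecylphenyl]boronic acid | CCCCCCCCCCCCCCCc1cc(OCc2ccccc2)cc(OCc2ccccc2)c1B(O)O | intermediate
14 | 2,4-bis(benzyloxy)-6-pentadecylphenyl dihydrogen borate | CCCCCCCCCCCCCCCc1cc(OCc2ccccc2)cc(OCc2ccccc2)c1OB(O)O | intermediate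
15 | 2,4-bis(benzyloxy)-6-pentadecylphenol | CCCCCCCCCCCCCCCc1cc(OCc2ccccc2)cc(OCc2ccccc2)c1O | intermediate
16 | 2,4-bis(benzyloxy)-6-pentadecylphenyl acetate | CCCCCCCCCCCCCCCc1cc(OCc2ccccc2)cc(OCc2ccccc2)c1OC(C)=O | intermediate
17 | 2,4-dihydroxy-6-pentadecylphenyl acetate | CCCCCCCCCCCCCCCc1cc(O)cc(O)c1OC(C)=O | target

**Step count**

Total step count: 6. Longest linear sequence: 5 steps (steps 1, 3, 4, 5 and 6 from 1,3,5-trifluorobenzene); step 2 supplies the Grignard reagent in a one-step side branch.

**Steps most likely to fail**

Step 3. Several processes could divert the key step: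
- lithiation of 5 between the two benzyloxy groups, which gives an aryllithium that cannot lose LiF;
- lithiation at a benzylic CH2 followed by [1,2]-Wittig rearrangement;
- capture of the aryne by aryllithium 9 or by the amide in place of the Grignard reagent;
- erosion of the regioselectivity of the addition;
- protonation of the hindered arylmagnesium before it meets the borate.

The fallback avoids the aryne and sets out from Grignard reagent 7. Kumada–Corriu cross-coupling of 7 with purchased 1-bromo-3,5-bis(benzyloxy)benzene (Brc1cc(OCc2ccccc2)cc(OCc2ccccc2)c1) under PdCl2(dppf) catalysis in refluxing THF should give 1,3-bis(benzyloxy)-5-pentadecylbenzene F1. Electrophilic bromination with NBS in MeCN at 0 °C, directed para to one benzyloxy group and ortho to the other, should then give 1,5-bis(benzyloxy)-2-bromo-3-pentadecylbenzene F2. Bromine–lithium exchange with n-BuLi at −78 °C, addition of trimethyl borate 8 and work-up with dilute HCl bring the sequence back to the route at boronic acid 13.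

Step 4. The doubly ortho-substituted, electron-rich boronic acid may undergo protodeboronation during isolation or in the oxidising medium, and the electron-rich phenol may be oxidised further toward a quinone. The fallback forms the C1–O bond by aryl migration from carbon instead of boron and sets out from arylmagnesium bromide 11, generated as in step 3. Quenching 11 with DMF in place of the borate, followed by dilute HCl, should give 2,4-bis(benzyloxy)-6-pentadecylbenzaldehyde F3. Baeyer–Villiger oxidation with mCPBA in CH2Cl2 should convert it into 2,4-bis(benzyloxy)-6-pentadecylphenyl formate F4. Methanolysis of the formate with catalytic K2CO3 in MeOH returns to the route at phenol 15.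

Step 6. The acetyl group may migrate from O1 to the newly freed neighbouring O2 hydroxyl, the acetate may be lost by solvolysis on the catalyst or during purification, or the second benzyl ether may be cleaved incompletely. The fallback reverses the order of deprotection and acylation and sets out from phenol 15. Hydrogenolysis (H2, Pd/C, EtOAc) should give 6-pentadecylbenzene-1,2,4-triol F5, which is acetylated without exposure to air (Ac2O, pyridine) to 6-pentadecylbenzene-1,2,4-triyl triacetate F6. Regioselective enzymatic alcoholysis (Candida antarctica lipase B, n-BuOH, tert-butyl methyl ether, rt) should remove the two accessible acetates at O4 and O2 and spare the one at O1, which is shielded by the pentadecyl chain. This returns to the route at target 17.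

**Further compounds**

F1 | step 3 | 1,3-bis(benzyloxy)-5-pentadecylbenzene | CCCCCCCCCCCCCCCc1cc(OCc2ccccc2)cc(OCc2ccccc2)c1
F2 | step 3 | 1,5-bis(benzyloxy)-2-bromo-3-pentadecylbenzene | CCCCCCCCCCCCCCCc1cc(OCc2ccccc2)cc(OCc2ccccc2)c1Br
F3 | step 4 | 2,4-bis(benzyloxy)-6-pentadecylbenzaldehyde | CCCCCCCCCCCCCCCc1cc(OCc2ccccc2)cc(OCc2ccccc2)c1C=O
F4 | step 4 | 2,4-bis(benzyloxy)-6-pentadecylphenyl formate | CCCCCCCCCCCCCCCc1cc(OCc2ccccc2)cc(OCc2ccccc2)c1OC=O
F5 | step 6 | 6-pentadecylbenzene-1,2,4-triol | CCCCCCCCCCCCCCCc1cc(O)cc(O)c1O
F6 | step 6 | 6-pentadecylbenzene-1,2,4-triyl triacetate | CCCCCCCCCCCCCCCc1cc(OC(C)=O)cc(OC(C)=O)c1OC(C)=O
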